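**Retrosynthetic overview**
1. Ring B is closed last. The 2-methyleneoxane is opened at O1–C6 to an acyclic α-oxy methyl ketone carrying a prenyl group. In the forward sense the ketone oxygen opens a prenyl bromonium ion 6-endo, and the oxocarbenium ion then loses a methyl proton, so the C–Br bond, the C–O bond and the enol ether form in one operation.
2. The quaternary carbinol carbon comes from a three-component union of an α-cyclohexyl vinyl ketone, an isobutenyl copper nucleophile and an electrophilic oxygen atom.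
3. The vinyl ketone comes from the isopropenyl group of a 2-bromo-1-chloro-p-menth-8-ene by ozonolysis, enol triflate formation and acetyl-anion coupling.
4. Ring A is closed first, at the C3–C4 bond of the p-menthene, which is the C1–C6 closure of a neryl cation equivalent. The distal olefin attacks a bromine-assisted primary carbon, and the terpinyl-type cation loses a proton.
5. The acyclic bromochloride comes from nerol (1) by catalytic enantioselective bromochlorination, which sets the first two stereocentres.

Assumption: the antipode named for the Schiff-base ligand (step 1) is taken to be the one that gives the drawn configurations. Both antipodes are available, so the other one is used if the sense is opposite. Both antipodes of the oxaziridine (step 6) are also available, and whichever gives the drawn configuration is meant.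

**Step 1**
Reactants: 1 nerol, (2Z)-3,7-dimethylocta-2,6-dien-1-ol
Product: 2 (2S,3S)-2-bromo-3-chloro-3,7-dimethyloct-6-en-1-ol
Conditions: NBS (1.1 equiv), ClTi(OiPr)3 (1.1 equiv), (S)-2,4-di-tert-butyl-6-{(E)-[(1-hydroxy-3,3-dimethyl-1,1-diphenylbutan-2-yl)imino]methyl}phenol (15 mol %), hexanes, −20 °C
Reagents that add atoms: N-bromosuccinimide, O=C1CCC(=O)N1Br; chlorotitanium triisopropoxide ClTi(OiPr)3, CC(C)O[Ti](Cl)(OC(C)C)OC(C)C
Why: This is a titanium/Schiff-base-catalysed enantioselective bromochlorination of an allylic alcohol, in which the alkoxide-bound titanium steers Br+ to one face of the allylic olefin only (the remote olefin is untouched) and delivers chloride anti at the tertiary carbon, so the ligand sets both carbon–halogen centres and anti addition to the Z-olefin gives the relative configuration that becomes the trans Br/Cl pair of ring A.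

**Step 2**
Reactants: 2 (2S,3S)-2-bromo-3-chloro-3,7-dimethyloct-6-en-1-ol
Product: 6 (1S,2S,4S)-2-bromo-1-chloro-1-methyl-4-(prop-1-en-2-yl)cyclohexane, via primary triflate 3 (not isolated), via bromonium ion 4 (not isolated), via tertiary carbocation 5 (not isolated)
Conditions: Tf2O (1.05 equiv), 2,6-di-tert-butyl-4-methylpyridine (DTBMP, 2.5 equiv), CH2Cl2, −78 °C; then 1,1,1,3,3,3-hexafluoropropan-2-ol (HFIP) co-solvent, −40 → 0 °C
Reagents that add atoms: none
Why: Proposed new method: the β-bromo primary triflate ionises in the ionising, non-nucleophilic medium with anchimeric help from bromine, the distal trisubstituted olefin opens the bromonium ion at its unhindered CH2 terminus anti to bromine through a chair, so Br is born equatorial, which forces Cl equatorial and CH3 axial from the fixed anti adduct and lets the side chain take the third equatorial site (the 1,3-cis Br/side-chain, trans Br/Cl array that trans-diaxial BrCl addition to a preformed 4-substituted 1-methylcyclohexene does not give), and the hindered pyridine takes a methyl proton from the terpinyl-type cation; the closest known reaction types are π-route solvolytic cyclisation of alkenyl sulfonates, bromonium-initiated cation–olefin cyclisation and enantiospecific bromonium generation from β-bromo leaving groups.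

**Step 3**
Reactants: 6 (1S,2S,4S)-2-bromo-1-chloro-1-methyl-4-(prop-1-en-2-yl)cyclohexane
Product: 8 1-[(1S,3S,4S)-3-bromo-4-chloro-4-methylcyclohexyl]ethan-1-one, via secondary ozonide 7 (not isolated)
Conditions: O3, CH2Cl2, −78 °C; then Me2S, −78 °C → rt
Reagents that add atoms: ozone, [O-][O+]=O
Why: Ozonolysis with reductive work-up (Criegee mechanism) cleaves the only C=C bond to the methyl ketone and touches neither the alkyl halides nor the three stereocentres.

**Step 4**
Reactants: 8 1-[(1S,3S,4S)-3-bromo-4-chloro-4-methylcyclohexyl]ethan-1-one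
Product: 10 1-[(1S,3S,4S)-3-bromo-4-chloro-4-methylcyclohexyl]ethenyl trifluoromethanesulfonate, via lithium enolate 9 (not isolated)
Conditions: LiN(iPr)2 (1.05 equiv), THF, −78 °C; then PhNTf2, −78 → 0 °C
Reagents that add atoms: N-phenylbis(trifluoromethanesulfonimide), O=S(=O)(N(c1ccccc1)S(=O)(=O)C(F)(F)F)C(F)(F)F
Why: Kinetic deprotonation at CH3 followed by O-sulfonylation (enol triflate formation) avoids enolisation toward the ring methine, so the adjacent ring stereocentre is not epimerised and no enolate carbon is placed 1,3 to the C–Br bond.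

**Step 5**
Reactants: 10 1-[(1S,3S,4S)-3-bromo-4-chloro-4-methylcyclohexyl]ethenyl trifluoromethanesulfonate; 11 tributyl(1-ethoxyethenyl)stannane
Product: 13 3-[(1S,3S,4S)-3-bromo-4-chloro-4-methylcyclohexyl]but-3-en-2-one, via 2-ethoxydiene 12 (not isolated)
Conditions: Pd(PPh3)4 (5 mol %), LiCl (3 equiv), THF, 65 °C; then 1 M HCl, THF, rt
Reagents that add atoms: tributyl(1-ethoxyethenyl)stannane, CCCC[Sn](CCCC)(CCCC)C(=C)OCC; water, O
Why: The Stille coupling (oxidative addition of the vinyl triflate to zerovalent palladium, chloride-assisted transmetalation, reductive elimination) is neutral and leaves the unactivated secondary bromide and tertiary chloride alone, and mild hydrolysis of the ethyl dienol ether unmasks the acetyl group without forming or touching a stereocentre.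

**Step 6**
Reactants: 13 3-[(1S,3S,4S)-3-bromo-4-chloro-4-methylcyclohexyl]but-3-en-2-one; 14 (2-methylprop-1-en-1-yl)magnesium bromide
Product: 17 (3R)-3-[(1S,3S,4S)-3-bromo-4-chloro-4-methylcyclohexyl]-6-methyl-3-[(triethylsilyl)oxy]hept-5-en-2-one, via magnesium enolate 15 (not isolated), via magnesium alkoxide 16 (not isolated)
Conditions: 14 (1.3 equiv), CuBr·SMe2 (20 mol %), THF, −78 °C; then (8,8-dichlorocamphorylsulfonyl)oxaziridine (1.5 equiv; the antipode that gives the 3R carbinol centre), −78 → −20 °C; then TESOTf (2 equiv), −78 → 0 °C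
Reagents that add atoms: (2-methylprop-1-en-1-yl)magnesium bromide, CC(C)=C[Mg]Br; (8,8-dichlorocamphorylsulfonyl)oxaziridine, CC1(C)C2CCC13CS(=O)(=O)N4OC34C2(Cl)Cl; triethylsilyl trifluoromethanesulfonate, CC[Si](CC)(CC)OS(=O)(=O)C(F)(F)F
Why: Copper-catalysed conjugate addition to the unsubstituted β-carbon of the s-trans-biased enone gives one tetrasubstituted (Z)-enolate regiospecifically, Davis enolate hydroxylation with the enantiopure N-sulfonyloxaziridine delivers oxygen to one enolate face under reagent control (the pseudo-symmetric ring has no bias of its own) and sets the carbinol centre as R, material from the minor enantiomer of 2 becomes a separable diastereomer here, and the alkoxide is capped in the same flask so that it cannot compete as a nucleophile in step 7.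

**Step 7**
Reactants: 17 (3R)-3-[(1S,3S,4S)-3-bromo-4-chloro-4-methylcyclohexyl]-6-methyl-3-[(triethylsilyl)oxy]hept-5-en-2-one
Product: 20 {[(3R,5R)-5-bromo-3-[(1S,3S,4S)-3-bromo-4-chloro-4-methylcyclohexyl]-6,6-dimethyl-2-methylideneoxan-3-yl]oxy}triethylsilane, via bromonium ion 18 (not isolated), via oxocarbenium ion 19 (not isolated)
Conditions: Et2SBr·SbCl5Br (BDSB, 0.98 equiv), MeNO2, −25 °C, 5 min; then iPr2NEt (5 equiv), −25 → 0 °C; chromatography on Et3N-deactivated silica
Reagents that add atoms: bromodiethylsulfonium bromopentachloroantimonate Et2SBr·SbCl5Br, CC[S+](Br)CC.Cl[Sb-](Cl)(Cl)(Cl)(Cl)Br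
Why: Proposed new method: Br+ transfer to the only olefin is reversible, the ketone oxygen opens the bromonium ion at the tertiary carbon (6-endo, Markovnikov, anti, so Br is equatorial) through the chair in which A(1,2) strain with the C-methyl of the nascent C=O+ bond puts the bulky cyclohexyl group axial and the silyloxy group equatorial, which sets C5 as R (Br cis to O-3), and the oxocarbenium salt is kept until all Br+ is spent and only then deprotonated at its single enolisable position (CH3), so the electron-rich enol ether never meets the brominating agent; the closest known reaction types are bromonium cyclisations terminated by the carbonyl oxygen of esters, carbonates and β-dicarbonyls, haloketalisation of unsaturated ketones, and amine-induced conversion of oxocarbenium ions into enol ethers.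

**Step 8**
Reactants: 20 {[(3R,5R)-5-bromo-3-[(1S,3S,4S)-3-bromo-4-chloro-4-methylcyclohexyl]-6,6-dimethyl-2-methylideneoxan-3-yl]oxy}triethylsilane
Product: 21 (3R,5R)-5-bromo-3-[(1S,3S,4S)-3-bromo-4-chloro-4-methylcyclohexyl]-6,6-dimethyl-2-methylideneoxan-3-ol (target)
Conditions: Bu4NF (1.1 equiv), THF, 0 °C; aqueous NaHCO3 work-up; Et3N-deactivated silica
Reagents that add atoms: none
Why: Fluoride-induced Si–O cleavage under non-acidic conditions frees the tertiary alcohol without protonating the enol ether, and the equatorial C–Br and C–Cl bonds have no antiperiplanar ring hydrogens for E2 loss, so all five stereocentres are retained.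

**Compound list**
1 | nerol, (2Z)-3,7-dimethylocta-2,6-dien-1-ol | CC(C)=CCC/C(C)=C\CO | starting material
2 | (2S,3S)-2-bromo-3-chloro-3,7-dimethyloct-6-en-1-ol | CC(C)=CCC[C@](C)(Cl)[C@@H](Br)CO | intermediate
3 | (2S,3S)-2-bromo-3-chloro-3,7-dimethyloct-6-en-1-yl trifluoromethanesulfonate | CC(C)=CCC[C@](C)(Cl)[C@@H](Br)COS(=O)(=O)C(F)(F)F | intermediate
4 | C1–C2 bromonium (bromiranium) ion derived from 3 | CC(C)=CCC[C@](C)(Cl)[C@H]1[Br+]C1 | intermediate
5 | 2-[(1S,3S,4S)-3-bromo-4-chloro-4-methylcyclohexyl]propan-2-ylium | C[C+](C)[C@H]1CC[C@](C)(Cl)[C@@H](Br)C1 | intermediate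
6 | (1S,2S,4S)-2-bromo-1-chloro-1-methyl-4-(prop-1-en-2-yl)cyclohexane | C=C(C)[C@H]1CC[C@](C)(Cl)[C@@H](Br)C1 | intermediate
7 | 3-[(1S,3S,4S)-3-bromo-4-chloro-4-methylcyclohexyl]-3-methyl-1,2,4-trioxolane | CC1(OCOO1)[C@H]2CC[C@](C)(Cl)[C@@H](Br)C2 | intermediate
8 | 1-[(1S,3S,4S)-3-bromo-4-chloro-4-methylcyclohexyl]ethan-1-one | CC(=O)[C@H]1CC[C@](C)(Cl)[C@@H](Br)C1 | intermediate
9 | lithium 1-[(1S,3S,4S)-3-bromo-4-chloro-4-methylcyclohexyl]ethen-1-olate | C=C(O[Li])[C@H]1CC[C@](C)(Cl)[C@@H](Br)C1 | intermediate
10 | 1-[(1S,3S,4S)-3-bromo-4-chloro-4-methylcyclohexyl]ethenyl trifluoromethanesulfonate | C=C(OS(=O)(=O)C(F)(F)F)[C@H]1CC[C@](C)(Cl)[C@@H](Br)C1 | intermediate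
11 | tributyl(1-ethoxyethenyl)stannane | CCCC[Sn](CCCC)(CCCC)C(=C)OCC | starting material
12 | (1S,2S,4S)-2-bromo-1-chloro-4-(3-ethoxybuta-1,3-dien-2-yl)-1-methylcyclohexane | C=C(OCC)C(=C)[C@H]1CC[C@](C)(Cl)[C@@H](Br)C1 | intermediate
13 | 3-[(1S,3S,4S)-3-bromo-4-chloro-4-methylcyclohexyl]but-3-en-2-one | CC(=O)C(=C)[C@H]1CC[C@](C)(Cl)[C@@H](Br)C1 | intermediate
14 | (2-methylprop-1-en-1-yl)magnesium bromide | CC(C)=C[Mg]Br | starting material
15 | bromomagnesium (2Z)-3-[(1S,3S,4S)-3-bromo-4-chloro-4-methylcyclohexyl]-6-methylhepta-2,5-dien-2-olate | C/C(O[Mg]Br)=C(/[C@H]1CC[C@](C)(Cl)[C@@H](Br)C1)CC=C(C)C | intermediate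
16 | bromomagnesium alkoxide of (3R)-3-[(1S,3S,4S)-3-bromo-4-chloro-4-methylcyclohexyl]-3-hydroxy-6-methylhept-5-en-2-one | CC(C)=CC[C@@](C(C)=O)(O[Mg]Br)[C@H]1CC[C@](C)(Cl)[C@@H](Br)C1 | intermediate
17 | (3R)-3-[(1S,3S,4S)-3-bromo-4-chloro-4-methylcyclohexyl]-6-methyl-3-[(triethylsilyl)oxy]hept-5-en-2-one | CC(C)=CC[C@@](C(C)=O)(O[Si](CC)(CC)CC)[C@H]1CC[C@](C)(Cl)[C@@H](Br)C1 | intermediate
18 | side-chain bromonium ion of 17 | CC1(C)[Br+][C@@H]1C[C@@](C(C)=O)(O[Si](CC)(CC)CC)[C@H]2CC[C@](C)(Cl)[C@@H](Br)C2 | intermediate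
19 | six-membered cyclic oxocarbenium ion (2-methyl, 5-bromo, 6,6-dimethyl, 3-silyloxy) | CC1=[O+]C(C)(C)[C@H](Br)C[C@@]1(O[Si](CC)(CC)CC)[C@H]2CC[C@](C)(Cl)[C@@H](Br)C2 | intermediate
20 | {[(3R,5R)-5-bromo-3-[(1S,3S,4S)-3-bromo-4-chloro-4-methylcyclohexyl]-6,6-dimethyl-2-methylideneoxan-3-yl]oxy}triethylsilane | C=C1OC(C)(C)[C@H](Br)C[C@@]1(O[Si](CC)(CC)CC)[C@H]2CC[C@](C)(Cl)[C@@H](Br)C2 | intermediate
21 | (3R,5R)-5-bromo-3-[(1S,3S,4S)-3-bromo-4-chloro-4-methylcyclohexyl]-6,6-dimethyl-2-methylideneoxan-3-ol | C=C1OC(C)(C)[C@H](Br)C[C@@]1(O)[C@H]1CC[C@](C)(Cl)[C@@H](Br)C1 | target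

**Step count**
Total step count: 8. Longest linear sequence: 8 steps, from nerol 1.

**The three steps most likely to fail**

**Step 2 (ring A closure).**
- Risks: the bromonium ion may be opened at its secondary carbon to give a cyclopentane, the tertiary chloride may ionise in competition, and the cation may lose the ring proton instead of a methyl proton.
- The fallback sets out from 2 and comes back at 8. It replaces the olefin terminator by a much stronger one that needs no proton loss.
- Treating 2 with MsCl and Et3N at −20 °C gives the primary mesylate F1.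
- Ozonolysis (O3, then Me2S) gives the aldehyde F2.
- Wittig olefination with Ph3P=C(CH3)OCH3 gives the methyl enol ether F3. Its E/Z ratio is irrelevant.
- Warming F3 in CH2Cl2/HFIP with DTBMP lets the enol ether attack the bromine-assisted primary carbon through the same all-equatorial chair. This gives the O-methyl oxocarbenium ion F4, which water converts directly into ketone 8. Steps 2 and 3 are both replaced.

**Step 7 (ring B closure).**
- Risks: halide capture or allylic proton loss from the bromonium ion, 5-exo closure, a 1,2-shift in the α-silyloxy oxocarbenium ion, and bromination of the product.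
- The fallback sets out from 17 and comes back at 20. It forms the ring at the other C–O bond, with C5 set by reagent control.
- Asymmetric epoxidation uses KHSO5 in K2CO3 buffer and the Shi ketone enantiomer that gives the (S)-epoxide. By the spiro model this is the L-fructose-derived 1,2:4,5-di-O-isopropylidene-β-L-erythro-2,3-hexodiulo-2,6-pyranose. The product is the epoxide F9.
- Li2NiBr4 opens F9 at the secondary carbon with inversion to give the bromohydrin F10.
- The tertiary hydroxyl of F10 adds to the ketone to give the hemiketal F11.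
- MsCl/Et3N dehydrates F11 toward its only α-hydrogens to give 20.

**Step 6 (carbinol centre).**
- Risks: slow oxygen transfer to the hindered enolate and only modest facial selectivity.
- The fallback sets out from 13 and comes back at 17. It replaces reagent-controlled enolate oxidation by 1,2-induction from a temporary carbinol.
- Reduction with BH3·SMe2 and (S)-1-methyl-3,3-diphenyltetrahydro-1H,3H-pyrrolo[1,2-c][1,3,2]oxazaborole (10 mol %) gives the allylic alcohol F5.
- Hydroxyl-directed epoxidation with VO(acac)2 and t-BuOOH gives the epoxy alcohol F6. It is erythro-selective because A(1,2) strain places the carbinol hydrogen next to the cyclohexyl group.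
- Reagent 14 with CuBr·SMe2 opens the terminal epoxide carbon to give the diol F7.
- Oxidation of the secondary alcohol with SO3·pyridine, DMSO and Et3N gives the hydroxy ketone F8.
- TESOTf with 2,6-lutidine then gives 17.

**Further compounds**
F1 | step 2 | (2S,3S)-2-bromo-3-chloro-3,7-dimethyloct-6-en-1-yl methanesulfonate | CC(C)=CCC[C@](C)(Cl)[C@@H](Br)COS(C)(=O)=O
F2 | step 2 | (2S,3S)-2-bromo-3-chloro-3-methyl-6-oxohexyl methanesulfonate | O=CCC[C@](C)(Cl)[C@@H](Br)COS(C)(=O)=O
F3 | step 2 | (2S,3S)-2-bromo-3-chloro-7-methoxy-3-methyloct-6-en-1-yl methanesulfonate (E/Z mixture) | COC(C)=CCC[C@](C)(Cl)[C@@H](Br)COS(C)(=O)=O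
F4 | step 2 | {1-[(1S,3S,4S)-3-bromo-4-chloro-4-methylcyclohexyl]ethylidene}(methyl)oxidanium | CC(=[O+]C)[C@H]1CC[C@](C)(Cl)[C@@H](Br)C1
F5 | step 6 | (2R)-3-[(1S,3S,4S)-3-bromo-4-chloro-4-methylcyclohexyl]but-3-en-2-ol | C[C@@H](O)C(=C)[C@H]1CC[C@](C)(Cl)[C@@H](Br)C1
F6 | step 6 | (1R)-1-{(2S)-2-[(1S,3S,4S)-3-bromo-4-chloro-4-methylcyclohexyl]oxiran-2-yl}ethan-1-ol | C[C@@H](O)[C@@]2(CO2)[C@H]1CC[C@](C)(Cl)[C@@H](Br)C1
F7 | step 6 | (2R,3R)-3-[(1S,3S,4S)-3-bromo-4-chloro-4-methylcyclohexyl]-6-methylhept-5-ene-2,3-diol | C[C@@H](O)[C@@](O)(CC=C(C)C)[C@H]1CC[C@](C)(Cl)[C@@H](Br)C1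
F8 | step 6 | (3R)-3-[(1S,3S,4S)-3-bromo-4-chloro-4-methylcyclohexyl]-3-hydroxy-6-methylhept-5-en-2-one | CC(=O)[C@@](O)(CC=C(C)C)[C@H]1CC[C@](C)(Cl)[C@@H](Br)C1
F9 | step 7 | (3R)-3-[(1S,3S,4S)-3-bromo-4-chloro-4-methylcyclohexyl]-4-[(2S)-3,3-dimethyloxiran-2-yl]-3-[(triethylsilyl)oxy]butan-2-one | CC1(C)O[C@H]1C[C@@](C(C)=O)(O[Si](CC)(CC)CC)[C@H]2CC[C@](C)(Cl)[C@@H](Br)C2
F10 | step 7 | (3R,5R)-5-bromo-3-[(1S,3S,4S)-3-bromo-4-chloro-4-methylcyclohexyl]-6-hydroxy-6-methyl-3-[(triethylsilyl)oxy]heptan-2-one | CC(C)(O)[C@H](Br)C[C@@](C(C)=O)(O[Si](CC)(CC)CC)[C@H]2CC[C@](C)(Cl)[C@@H](Br)C2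
F11 | step 7 | (3R,5R)-5-bromo-3-[(1S,3S,4S)-3-bromo-4-chloro-4-methylcyclohexyl]-2,6,6-trimethyl-3-[(triethylsilyl)oxy]oxan-2-ol (anomers) | CC1(O)OC(C)(C)[C@H](Br)C[C@@]1(O[Si](CC)(CC)CC)[C@H]2CC[C@](C)(Cl)[C@@H](Br)C2
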